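The pitfall is to take a percent column as a property of the recipe, when its denominator is the substrate charge and the last substrate readings still stand at 85.3% in eta and 77.9% in gamma.

| setting | eta | gamma | Sunday's | Saturday's |
|---|---|---|---|---|
| substrate | 0.25 M (fed, over 6.0 s) | 0.25 M (fed, over 6.0 s) | 0.25 M (fed, over 6.0 s) | 0.25 M |
| reagent | 0.043 M | 0.17 M | 0.125 M | 0.0300 M |
| free catalyst | 38 mM | 38 mM | 38 mM | 38 mM |
| remark | run made earlier; the fed solution adds 0.20 times the starting volume | run made earlier; the fed solution adds 0.20 times the starting volume | the fed solution adds 0.20 times the starting volume | everything together at the start, the whole solution of substrate included, so that from the start the volume is larger by 0.20 times the starting volume |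
| time |  |  | 2.0 min | 2.0 min |

| run | time / s | target / % | substrate / % |
|---|---|---|---|
| eta | 20.0 | 12.7 | 87.1 |
| eta | 40.0 | 12.2 | 86.4 |
| eta | 60.0 | 13.4 | 85.5 |
| eta | 80.0 | 13.7 | 86.1 |
| eta | 90.0 | 13.6 | 86.2 |
| eta | 120 | 13.3 | 85.3 |
| gamma | 10.0 | 18.9 | 79.6 |
| gamma | 15.0 | 19.3 | 79.9 |
| gamma | 25.0 | 20.7 | 79.3 |
| gamma | 40.0 | 20.4 | 78.9 |
| gamma | 80.0 | 20.8 | 78.2 |
| gamma | 120 | 20.3 | 77.9 |

(standard deviation of a reading: 0.5 percentage points)

- which of the two ends with the higher amount of target, in percent of the substrate charged ("neither" if they lie within 2 percentage points) (Sunday's / Saturday's / neither)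
- target at the end, in percent of the substrate charged, Sunday's
- target at the end, in percent of the substrate charged, Saturday's

- charges are per starting volume, the dose included; the dosed solution carries all of it
- the numbers in the tables scatter by 0.5 percentage points (one standard deviation)
- candidate steps: reagent + free catalyst -> catalyst intermediate A; substrate + catalyst intermediate A <-> catalyst intermediate B; catalyst intermediate B -> catalyst intermediate C; catalyst intermediate C <-> free catalyst + target; 2 reagent -> self-condensation product; reagent <-> dormant form

So reckon in molar, and follow the run slowly.

1. The first instants. By the candidate steps, reagent meets free catalyst and forms catalyst intermediate A while substrate arrives over 6.0 s. Gamma's last readings average 20.5% of target, and its first reading, at 10.0 s, already shows 18.9%, nearly all of that.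

2. The middle. Multiply the last readings by the charge and you get the harvest: 0.0338 M in eta from 0.043 M of reagent, and 0.0512 M in gamma from 0.17 M. The share of reagent ending as target falls from 78.6% in eta to 30.1% in gamma. You expect that direction if two reagent meeting each other compete with capture by the catalyst. Gamma's harvest is larger than its catalyst charge, so its catalyst has turned over.

3. The end. Eta's target readings from 60.0 s on lie between 13.3% and 13.7%. The candidate steps spend one reagent per target, and eta's substrate left, 0.213 M, exceeds its reagent charge, so I suspect reagent has stopped eta.

4. My reckoning. Let the harvest grow as a power of the reagent charge, with exponent 0.302 read from the two runs. Sunday's harvest is then 0.0467 M, the target in molar per starting volume once the flask stands still, or 18.7% of 0.25 M.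

5. Saturday's reagent lies below eta's, so I keep eta's share and get 0.0236 M, or 9.44%, a rough figure, since Saturday's flask is not fed as eta was. Its charge caps it at 12.0%. Sunday's stands higher than Saturday's by 9.2 percentage points, where the margin is 2 points.

The forecast, holding that “reagent, not time, sets the yield”, names Sunday's, with 19% against 10.7%.

The flask gives Sunday's: 20.1% for Sunday's and 9.99% for Saturday's.

    reagent + free catalyst → catalyst intermediate A (k = 75.4 M⁻¹ s⁻¹)
    substrate + catalyst intermediate A ⇌ catalyst intermediate B (K = 52.3 M⁻¹, k = 5.83 M⁻¹ s⁻¹)
    catalyst intermediate B → catalyst intermediate C (k = 1.14 s⁻¹)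
    catalyst intermediate C ⇌ free catalyst + target (K = 0.570 M, k = 1.24 s⁻¹)
    2 reagent → self-condensation product (k = 9.98 M⁻¹ s⁻¹)
    reagent ⇌ dormant form (K = 3.93, k = 0.0483 s⁻¹)

Sunday's 20.1% is a harvest of 0.0503 M, against my 0.0467 M. Reagent, the limiting reagent there, stands at 0% of its charge at 2.00 min, with 79% of the substrate left. Now take the same flask as Sunday's with 0.062 M of substrate. Carry the harvest over unchanged and divide: 0.0467 M over 0.062 M gives 75.3%. That neighbour gives 76.5% of target, a harvest of 0.0474 M, and leaves 19.5% of its substrate.

The earlier runs and the new flask come from a simulation for substances that don't exist; scatter was added.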